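**Assumption:** the SMILES has no stereocentre and no assigned axial descriptor, so the hindered 8,8' biaryl axis is formed without control (racemic if rotation is slow), which matches the structure as drawn.

**Retrosynthetic overview**
- The target is the symmetric 8,8'-dimer of 6-hydroxygenistein; the last step is global O-demethylation of its octamethyl ether.
- The 8–8' biaryl bond comes from Ullmann homocoupling of 8-iodo-5,6,7,4'-tetramethoxyisoflavone.
- The iodide comes from electrophilic iodination at C8, the only free position of ring A.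
- Ring C comes from one-carbon annulation (DMF-DMA) of a 2-hydroxydeoxybenzoin, itself made by BF3-mediated ortho-acylation of 3,4,5-trimethoxyphenol with 4-methoxyphenylacetic acid.
- Ring order: rings A and B are bought, ring C is closed in step 2, the biaryl axis is made in step 4.

**Route**

Step 1
Reactants: 1 3,4,5-trimethoxyphenol; 2 2-(4-methoxyphenyl)acetic acid
Product: 3 1-(2-hydroxy-4,5,6-trimethoxyphenyl)-2-(4-methoxyphenyl)ethan-1-one
Conditions: BF3·OEt2 (neat), 85 °C, 2 h; aq NaOAc work-up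
Reagents that add atoms: none
Why: BF3-mediated Friedel–Crafts (Fries-type) C-acylation goes ortho to the free OH (both ortho sites are equivalent, para is blocked by OMe) and stops at the chelated ortho-hydroxy ketone, so one regioisomer forms and no stereocentre is created.

Step 2
Reactants: 3 1-(2-hydroxy-4,5,6-trimethoxyphenyl)-2-(4-methoxyphenyl)ethan-1-one
Product: 5 5,6,7-trimethoxy-3-(4-methoxyphenyl)-4H-chromen-4-one (5,6,7,4'-tetramethoxyisoflavone), via enaminone 4 (not isolated)
Conditions: DMF-DMA (3 equiv), toluene, 100 °C, 4 h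
Reagents that add atoms: N,N-dimethylformamide dimethyl acetal, COC(OC)N(C)C
Why: Condensation of the activated benzylic CH2 with DMF-DMA gives enaminone 4, whose ortho-OH adds in conjugate fashion and expels dimethylamine (addition–elimination) to close ring C, the standard deoxybenzoin-to-isoflavone annulation.

Step 3
Reactants: 5 5,6,7-trimethoxy-3-(4-methoxyphenyl)-4H-chromen-4-one
Product: 6 8-iodo-5,6,7-trimethoxy-3-(4-methoxyphenyl)-4H-chromen-4-one
Conditions: NIS (1.1 equiv), TFA (0.3 equiv), MeCN, 0 °C to rt, dark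
Reagents that add atoms: N-iodosuccinimide, O=C1CCC(=O)N1I
Why: Electrophilic aromatic iodination is selective for C8, the only unsubstituted carbon of ring A, because it is activated by O1 and 7-OMe (ortho) and 5-OMe (para) far more than any position of the mono-alkoxy ring B.

Step 4
Reactants: 6 8-iodo-5,6,7-trimethoxy-3-(4-methoxyphenyl)-4H-chromen-4-one (two molecules)
Product: 8 5,5',6,6',7,7'-hexamethoxy-3,3'-bis(4-methoxyphenyl)-4H,4'H-[8,8'-bichromene]-4,4'-dione, via arylcopper species 7 (not isolated)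
Conditions: activated Cu powder (6 equiv), DMF, 150 °C, Ar, 16 h
Reagents that add atoms: none
Why: In this Ullmann reductive homocoupling copper metal inserts into the C–I bond to give arylcopper 7, which couples with a second molecule of 6; the flanking alkoxy groups are tolerated, and the axis forms without stereocontrol because none is required.

Step 5
Reactants: 8 5,5',6,6',7,7'-hexamethoxy-3,3'-bis(4-methoxyphenyl)-4H,4'H-[8,8'-bichromene]-4,4'-dione
Product: 10 5,5',6,6',7,7'-hexahydroxy-3,3'-bis(4-hydroxyphenyl)-4H,4'H-[8,8'-bichromene]-4,4'-dione (CNP0254964.0), via octakis(dibromoboryl) borate ester 9 (not isolated)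
Conditions: BBr3 (1 M in CH2Cl2, 20 equiv), CH2Cl2, −78 °C to rt, 24 h, Ar; then H2O, 0 °C
Reagents that add atoms: none
Why: In this Lewis-acid aryl methyl ether cleavage BBr3 binds each methoxy oxygen and bromide removes the methyl by SN2, giving borate 9 that hydrolyses on quench, while the low temperature avoids the hot protic-acid ring opening and reclosure (Wessely–Moser rearrangement) that would move the biaryl bond from C8 to C6.

**Compound list**

1 | 3,4,5-trimethoxyphenol | COc1cc(O)cc(OC)c1OC | starting material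
2 | 2-(4-methoxyphenyl)acetic acid | COc1ccc(CC(=O)O)cc1 | starting material
3 | 1-(2-hydroxy-4,5,6-trimethoxyphenyl)-2-(4-methoxyphenyl)ethan-1-one | COc1ccc(CC(=O)c2c(O)cc(OC)c(OC)c2OC)cc1 | intermediate
4 | 3-(dimethylamino)-1-(2-hydroxy-4,5,6-trimethoxyphenyl)-2-(4-methoxyphenyl)prop-2-en-1-one (not isolated; push-pull C=C of no fixed geometry) | COc1ccc(cc1)C(=CN(C)C)C(=O)c1c(O)cc(OC)c(OC)c1OC | intermediate
5 | 5,6,7-trimethoxy-3-(4-methoxyphenyl)-4H-chromen-4-one | COc1ccc(cc1)-c1coc2cc(OC)c(OC)c(OC)c2c1=O | intermediate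
6 | 8-iodo-5,6,7-trimethoxy-3-(4-methoxyphenyl)-4H-chromen-4-one | COc1ccc(cc1)-c1coc2c(I)c(OC)c(OC)c(OC)c2c1=O | intermediate
7 | [5,6,7-trimethoxy-3-(4-methoxyphenyl)-4-oxo-4H-chromen-8-yl]copper (not isolated) | COc1ccc(cc1)-c1coc2c([Cu])c(OC)c(OC)c(OC)c2c1=O | intermediate
8 | 5,5',6,6',7,7'-hexamethoxy-3,3'-bis(4-methoxyphenyl)-4H,4'H-[8,8'-bichromene]-4,4'-dione | COc1ccc(cc1)-c1coc2c(-c3c(OC)c(OC)c(OC)c4c(=O)c(-c5ccc(OC)cc5)coc34)c(OC)c(OC)c(OC)c2c1=O | intermediate
9 | octakis(O-dibromoboryl) derivative of 10 (idealised aryl borate present before the aqueous quench; not isolated) | BrB(Br)Oc1ccc(cc1)-c1coc2c(-c3c(OB(Br)Br)c(OB(Br)Br)c(OB(Br)Br)c4c(=O)c(-c5ccc(OB(Br)Br)cc5)coc34)c(OB(Br)Br)c(OB(Br)Br)c(OB(Br)Br)c2c1=O | intermediate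
10 | 5,5',6,6',7,7'-hexahydroxy-3,3'-bis(4-hydroxyphenyl)-4H,4'H-[8,8'-bichromene]-4,4'-dione | O=c1c(-c2ccc(O)cc2)coc2c(-c3c(O)c(O)c(O)c4c(=O)c(-c5ccc(O)cc5)coc34)c(O)c(O)c(O)c12 | target

**Totals:** 5 steps in all; longest linear sequence 5 steps (1 → 3 → 5 → 6 → 8 → 10).

**Steps most likely to fail, with fallbacks** (step 4 is the most exposed, then step 5, then step 3; given here in route order)

Step 3 (iodination could also touch ring B or over-iodinate). The fallback sets out from 3 and comes back at 6. The iodine is put in before ring C exists, where the free phenol directs it: 3 is treated with NIS in CH2Cl2 at 0 °C. The only free carbon of the phenol ring, ortho to OH, is far more nucleophilic than the anisyl ring. This gives 1-(2-hydroxy-3-iodo-4,5,6-trimethoxyphenyl)-2-(4-methoxyphenyl)ethan-1-one F1. Heating F1 with DMF-DMA in toluene at 100 °C forms 3-(dimethylamino)-1-(2-hydroxy-3-iodo-4,5,6-trimethoxyphenyl)-2-(4-methoxyphenyl)prop-2-en-1-one F2 (not isolated), which cyclises to 6.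

Step 4 (Ullmann coupling to a biaryl with four ortho oxygens may stall or give mainly hydrodeiodinated 5). The fallback sets out from 6 and comes back at 8. It replaces the copper homocoupling by a cross-coupling on zerovalent palladium. One half of 6 undergoes Miyaura borylation (Pd(dppf)Cl2, B2pin2, KOAc, dioxane, 90 °C) to give 5,6,7-trimethoxy-3-(4-methoxyphenyl)-8-(4,4,5,5-tetramethyl-1,3,2-dioxaborolan-2-yl)-4H-chromen-4-one F3. F3 is then joined to the other half of 6 by Suzuki–Miyaura coupling under conditions suited to tetra-ortho-substituted biaryls (Pd(OAc)2, SPhos, K3PO4, toluene/H2O, 100 °C) to give 8.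

Step 5 (eightfold demethylation may stop at insoluble partly cleaved boron complexes, and the product is an air-sensitive bis-pyrogallol). The fallback sets out from 6 and comes back at 10. The methyl ethers are removed at the monomer stage, where only four must go, and hydrogenolysable benzyl ethers are carried through the coupling.
- 6 with BBr3 in CH2Cl2 (−78 °C to rt) gives the tetrakis(O-dibromoboryl) borate of the iodo-isoflavone F4 (not isolated), hydrolysed on quench to 5,6,7-trihydroxy-3-(4-hydroxyphenyl)-8-iodo-4H-chromen-4-one F5.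
- BnBr, K2CO3, DMF, 80 °C under Ar gives 5,6,7-tris(benzyloxy)-3-[4-(benzyloxy)phenyl]-8-iodo-4H-chromen-4-one F6.
- Ullmann coupling (activated Cu, DMF, 150 °C) proceeds through [5,6,7-tris(benzyloxy)-3-(4-(benzyloxy)phenyl)-4-oxo-4H-chromen-8-yl]copper F7 (not isolated) to 5,5',6,6',7,7'-hexakis(benzyloxy)-3,3'-bis[4-(benzyloxy)phenyl]-4H,4'H-[8,8'-bichromene]-4,4'-dione F8.
- Neutral hydrogenolysis of F8 (H2, Pd/C, THF/MeOH, rt) gives 10.

**Further compounds**

F1 | step 3 | 1-(2-hydroxy-3-iodo-4,5,6-trimethoxyphenyl)-2-(4-methoxyphenyl)ethan-1-one | COc1ccc(CC(=O)c2c(O)c(I)c(OC)c(OC)c2OC)cc1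
F2 | step 3 | 3-(dimethylamino)-1-(2-hydroxy-3-iodo-4,5,6-trimethoxyphenyl)-2-(4-methoxyphenyl)prop-2-en-1-one (not isolated) | COc1ccc(cc1)C(=CN(C)C)C(=O)c1c(O)c(I)c(OC)c(OC)c1OC
F3 | step 4 | 5,6,7-trimethoxy-3-(4-methoxyphenyl)-8-(4,4,5,5-tetramethyl-1,3,2-dioxaborolan-2-yl)-4H-chromen-4-one | COc1ccc(cc1)-c1coc2c(B3OC(C)(C)C(C)(C)O3)c(OC)c(OC)c(OC)c2c1=O
F4 | step 5 | tetrakis(O-dibromoboryl) derivative of F5 (idealised aryl borate, not isolated) | BrB(Br)Oc1ccc(cc1)-c1coc2c(I)c(OB(Br)Br)c(OB(Br)Br)c(OB(Br)Br)c2c1=O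
F5 | step 5 | 5,6,7-trihydroxy-3-(4-hydroxyphenyl)-8-iodo-4H-chromen-4-one | O=c1c(-c2ccc(O)cc2)coc2c(I)c(O)c(O)c(O)c12
F6 | step 5 | 5,6,7-tris(benzyloxy)-3-[4-(benzyloxy)phenyl]-8-iodo-4H-chromen-4-one | O=c1c(-c2ccc(OCc3ccccc3)cc2)coc2c(I)c(OCc3ccccc3)c(OCc3ccccc3)c(OCc3ccccc3)c12
F7 | step 5 | [5,6,7-tris(benzyloxy)-3-(4-(benzyloxy)phenyl)-4-oxo-4H-chromen-8-yl]copper (not isolated) | O=c1c(-c2ccc(OCc3ccccc3)cc2)coc2c([Cu])c(OCc3ccccc3)c(OCc3ccccc3)c(OCc3ccccc3)c12
F8 | step 5 | 5,5',6,6',7,7'-hexakis(benzyloxy)-3,3'-bis[4-(benzyloxy)phenyl]-4H,4'H-[8,8'-bichromene]-4,4'-dione | O=c1c(-c2ccc(OCc3ccccc3)cc2)coc2c(-c3c(OCc4ccccc4)c(OCc4ccccc4)c(OCc4ccccc4)c4c(=O)c(-c5ccc(OCc6ccccc6)cc5)coc34)c(OCc3ccccc3)c(OCc3ccccc3)c(OCc3ccccc3)c12
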